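The pyran ring is disconnected at O1–C2. With a C3=C4 double bond in place, the chain O1–C8a–C4a–C4–C3–C2 of rings A and C is a latent 1-oxatriene: an ortho-quinone methide of ring A carrying the 1-arylvinyl unit of ring B. One operation, an amine-catalysed Petasis borono-Mannich union of a ring A salicylaldehyde with a ring B 1-arylvinylboronate, makes C3–C4, releases this quinone methide and closes O1–C2 by oxa-6π electrocyclisation. Its precursors are thus only an aldehyde and a vinylboronate. Iridium-catalysed asymmetric hydrogenation then sets C3 (R), and a late aromatic Claisen rearrangement installs the 1,1-dimethylallyl group after all hydrogenations.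

Key step: step 7

Remark: isoflavan numbering is used (O1, C2, C3, C4, C4a, C5 to C8, C8a; ring B C1' to C6'). The target descriptor corresponds to (3R) (C2 > C1' > C4 > H). SEM = 2-(trimethylsilyl)ethoxymethyl; BArF = tetrakis[3,5-bis(trifluoromethyl)phenyl]borate. Compounds 1, 2 and 7 are taken as catalogue chemicals.

Step 1
Reactants: 1 2-iodobenzene-1,3-diol; 2 2-methylbut-3-en-2-ol
Product: 4 2-(3-hydroxy-3-methylbutyl)benzene-1,3-diol, via alkylborane 3 (not isolated)
Conditions: 2, 9-BBN, THF, 0 °C to rt; then 1, PdCl2(dppf) (5 mol%), aq. NaOH, THF, 65 °C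
Reagents that add atoms: none
Why: B-alkyl Suzuki–Miyaura coupling: 9-BBN should hydroborate the terminal alkene of 2 at the CH2 terminus faster than it reacts with the hindered tertiary hydroxyl, and the primary alkylborane 3 should then transfer its alkyl group to the aryl iodide, which puts the complete saturated C8 side chain in place with no alkene left to reduce later.

Step 2
Reactants: 4 2-(3-hydroxy-3-methylbutyl)benzene-1,3-diol
Product: 5 2,4-dihydroxy-3-(3-hydroxy-3-methylbutyl)benzaldehyde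
Conditions: MgCl2, Et3N, paraformaldehyde, MeCN, reflux
Reagents that add atoms: paraformaldehyde (as formaldehyde), C=O
Why: Magnesium phenoxide-directed ortho-formylation (a second equivalent of formaldehyde oxidises the intermediate benzylic alkoxide by hydride transfer) can only attack the two equivalent positions ortho to a hydroxyl, so one aldehyde should form, and the basic medium leaves the tertiary alcohol untouched.

Step 3
Reactants: 5 2,4-dihydroxy-3-(3-hydroxy-3-methylbutyl)benzaldehyde
Product: 6 2-hydroxy-3-(3-hydroxy-3-methylbutyl)-4-(SEM-oxy)benzaldehyde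
Conditions: SEMCl (1.05 equiv), K2CO3, acetone, 0 °C to rt
Reagents that add atoms: 2-(trimethylsilyl)ethoxymethyl chloride (SEMCl), C[Si](C)(C)CCOCCl
Why: Williamson etherification under weak base: the 2-hydroxyl is tied up in a hydrogen bond to the formyl group, so the more acidic free 4-hydroxyl should be alkylated selectively, carbonate does not deprotonate the tertiary alcohol, and the free 2-hydroxyl is kept for the key step.

Step 4
Reactants: 7 1-[4-(benzyloxy)-2-hydroxyphenyl]ethan-1-one
Product: 8 1-[4-(benzyloxy)-2-(SEM-oxy)phenyl]ethan-1-one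
Conditions: NaH (1.05 equiv), DMF, 0 °C; then SEMCl, 0 °C to rt
Reagents that add atoms: 2-(trimethylsilyl)ethoxymethyl chloride (SEMCl), C[Si](C)(C)CCOCCl
Why: Williamson etherification of the sodium phenoxide: one equivalent of NaH deprotonates only the phenol, and SEMCl caps it with a group that is stable to base and hydrogenation and labile to fluoride.

Step 5
Reactants: 8 1-[4-(benzyloxy)-2-(SEM-oxy)phenyl]ethan-1-one
Product: 9 1-[4-(benzyloxy)-2-(SEM-oxy)phenyl]ethenyl trifluoromethanesulfonate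
Conditions: KN(SiMe3)2, THF, −78 °C; then PhNTf2, −78 to 0 °C
Reagents that add atoms: N-phenylbis(trifluoromethanesulfonimide) (PhNTf2), O=S(=O)(N(c1ccccc1)S(=O)(=O)C(F)(F)F)C(F)(F)F
Why: Deprotonation of the only enolisable position gives the potassium enolate, whose O-sulfonylation by PhNTf2 should give the 1-arylvinyl triflate (enol triflate formation).

Step 6
Reactants: 9 1-[4-(benzyloxy)-2-(SEM-oxy)phenyl]ethenyl trifluoromethanesulfonate
Product: 10 2-{1-[4-(benzyloxy)-2-(SEM-oxy)phenyl]ethenyl}-4,4,5,5-tetramethyl-1,3,2-dioxaborolane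
Conditions: B2pin2, PdCl2(PPh3)2 (3 mol%), PPh3, KOPh, toluene, 50 °C
Reagents that add atoms: bis(pinacolato)diboron (B2pin2), CC1(C)OB(OC1(C)C)B1OC(C)(C)C(C)(C)O1
Why: Miyaura borylation: oxidative addition of the alkenyl triflate to zerovalent palladium, phenoxide-assisted transmetalation with B2pin2 and reductive elimination should give the 1-arylvinyl pinacol boronate with boron on the future C3.

Step 7
Reactants: 6 2-hydroxy-3-(3-hydroxy-3-methylbutyl)-4-(SEM-oxy)benzaldehyde; 10 2-{1-[4-(benzyloxy)-2-(SEM-oxy)phenyl]ethenyl}-4,4,5,5-tetramethyl-1,3,2-dioxaborolane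
Product: 13 4-{3-[4-(benzyloxy)-2-(SEM-oxy)phenyl]-7-(SEM-oxy)-2H-chromen-8-yl}-2-methylbutan-2-ol, via Mannich base 11 (not isolated), via ortho-quinone methide 12 (not isolated)
Conditions: Bn2NH (40 mol%), 1,4-dioxane/H2O, 90 °C
Reagents that add atoms: none
Why: Bn2NH condenses with aldehyde 6 to an iminium ion while the neighbouring phenoxide binds the boron of 10, and the resulting boronate transfers its 1-arylvinyl group intramolecularly to the iminium carbon (Petasis borono-Mannich reaction), which makes C3–C4 and gives Mannich base 11. At 90 °C the ortho-hydroxybenzylamine 11 expels Bn2NH to give ortho-quinone methide 12, in which O1=C8a–C4a=C4–C3=C2 is a 1-oxatriene. Thermal disrotatory oxa-6π electrocyclisation of 12 forms the O1–C2 bond, closes the six-membered pyran ring in a pericyclic mode (not a polar exo or endo closure) and restores the aromaticity of ring A, which drives the sequence. The closest known reaction type is the amine-catalysed Petasis synthesis of 2H-chromenes from salicylaldehydes and alkenylboron reagents. No stereocentre is formed, since C3 stays trigonal until step 8. The step needs carbon–carbon bond formation only at the formyl carbon and only through the boron-bearing carbon, so that the aryl group ends at C3 and the CH2 terminus at C2; this is secured by the free 2-hydroxyl of 6, which delivers the boronate to the adjacent iminium carbon, while the 7-oxygen is blocked as its SEM ether.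

Step 8
Reactants: 13 4-{3-[4-(benzyloxy)-2-(SEM-oxy)phenyl]-7-(SEM-oxy)-2H-chromen-8-yl}-2-methylbutan-2-ol
Product: 14 4-{(3R)-3-[4-(benzyloxy)-2-(SEM-oxy)phenyl]-7-(SEM-oxy)-3,4-dihydro-2H-chromen-8-yl}-2-methylbutan-2-ol
Conditions: [Ir(cod)(L)]BArF (2 mol%; L = tBu-PHOX, enantiomer chosen by a test run to deliver H2 to the Si face of C3), H2 (50 bar), CH2Cl2, rt
Reagents that add atoms: none
Why: Asymmetric hydrogenation of an unfunctionalised trisubstituted cyclic styrene by a cationic iridium phosphine–oxazoline catalyst, a reaction type established for 3-aryl-2H-chromenes: the chiral ligand controls the face, hydrogen delivery to the Si face of C3 sets (3R), and the benzyl ether, SEM ethers and tertiary alcohol should be tolerated.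

Step 9
Reactants: 14 4-{(3R)-3-[4-(benzyloxy)-2-(SEM-oxy)phenyl]-7-(SEM-oxy)-3,4-dihydro-2H-chromen-8-yl}-2-methylbutan-2-ol
Product: 15 4-{(3R)-3-[4-hydroxy-2-(SEM-oxy)phenyl]-7-(SEM-oxy)-3,4-dihydro-2H-chromen-8-yl}-2-methylbutan-2-ol
Conditions: H2 (1 atm), Pd/C, EtOAc, rt
Reagents that add atoms: none
Why: Hydrogenolysis of the benzyl ether frees only the 4'-hydroxyl, because the SEM ethers, the chroman and the tertiary alcohol are inert to H2 over Pd/C.

Step 10
Reactants: 15 4-{(3R)-3-[4-hydroxy-2-(SEM-oxy)phenyl]-7-(SEM-oxy)-3,4-dihydro-2H-chromen-8-yl}-2-methylbutan-2-ol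
Product: 16 4-{(3R)-3-[4-(3-methylbut-2-enyloxy)-2-(SEM-oxy)phenyl]-7-(SEM-oxy)-3,4-dihydro-2H-chromen-8-yl}-2-methylbutan-2-ol
Conditions: prenyl bromide, K2CO3, acetone, 50 °C
Reagents that add atoms: prenyl bromide (1-bromo-3-methylbut-2-ene), CC(C)=CCBr
Why: Williamson etherification: the only free phenol is alkylated at oxygen by the primary allylic bromide under carbonate, which touches neither the tertiary alcohol nor the SEM ethers.

Step 11
Reactants: 16 4-{(3R)-3-[4-(3-methylbut-2-enyloxy)-2-(SEM-oxy)phenyl]-7-(SEM-oxy)-3,4-dihydro-2H-chromen-8-yl}-2-methylbutan-2-ol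
Product: 18 4-{(3R)-3-[4-hydroxy-5-(2-methylbut-3-en-2-yl)-2-(SEM-oxy)phenyl]-7-(SEM-oxy)-3,4-dihydro-2H-chromen-8-yl}-2-methylbutan-2-ol, via ortho-dienone 17 (not isolated)
Conditions: PhNEt2, 190 °C, sealed tube
Reagents that add atoms: none
Why: Aromatic Claisen rearrangement: the [3,3]-sigmatropic shift inverts the allyl unit, so the quaternary carbon of the 1,1-dimethylallyl group bonds to the ortho carbon C5' (C3' is flanked by the SEM ether and is disfavoured for a tertiary carbon terminus), ortho-dienone 17 tautomerises to the phenol, the weakly basic solvent suppresses acid-promoted follow-up reactions, and C3 has no pathway for epimerisation.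

Step 12
Reactants: 18 4-{(3R)-3-[4-hydroxy-5-(2-methylbut-3-en-2-yl)-2-(SEM-oxy)phenyl]-7-(SEM-oxy)-3,4-dihydro-2H-chromen-8-yl}-2-methylbutan-2-ol
Product: 19 (3R)-3-[2,4-dihydroxy-5-(2-methylbut-3-en-2-yl)phenyl]-8-(3-hydroxy-3-methylbutyl)-3,4-dihydro-2H-chromen-7-ol
Conditions: TBAF (excess), THF/DMPU, 60 °C, under argon
Reagents that add atoms: none
Why: Fluoride attacks silicon and each SEM group fragments (β-elimination to Me3SiF and ethylene, then loss of formaldehyde from the hemiacetal anion), so both phenols are freed without acid, which spares the tertiary alcohol, the 1,1-dimethylallyl group and the C3 stereocentre.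

Compound list
1 | 2-iodobenzene-1,3-diol | Oc1cccc(O)c1I | starting material
2 | 2-methylbut-3-en-2-ol | C=CC(C)(C)O | starting material
3 | 4-(9-borabicyclo[3.3.1]nonan-9-yl)-2-methylbutan-2-ol | CC(C)(O)CCB1C2CCCC1CCC2 | intermediate
4 | 2-(3-hydroxy-3-methylbutyl)benzene-1,3-diol | CC(C)(O)CCc1c(O)cccc1O | intermediate
5 | 2,4-dihydroxy-3-(3-hydroxy-3-methylbutyl)benzaldehyde | CC(C)(O)CCc1c(O)ccc(C=O)c1O | intermediate
6 | 2-hydroxy-3-(3-hydroxy-3-methylbutyl)-4-(SEM-oxy)benzaldehyde | CC(C)(O)CCc1c(OCOCC[Si](C)(C)C)ccc(C=O)c1O | intermediate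
7 | 1-[4-(benzyloxy)-2-hydroxyphenyl]ethan-1-one | CC(=O)c1ccc(OCc2ccccc2)cc1O | starting material
8 | 1-[4-(benzyloxy)-2-(SEM-oxy)phenyl]ethan-1-one | CC(=O)c1ccc(OCc2ccccc2)cc1OCOCC[Si](C)(C)C | intermediate
9 | 1-[4-(benzyloxy)-2-(SEM-oxy)phenyl]ethenyl trifluoromethanesulfonate | C=C(OS(=O)(=O)C(F)(F)F)c1ccc(OCc2ccccc2)cc1OCOCC[Si](C)(C)C | intermediate
10 | 2-{1-[4-(benzyloxy)-2-(SEM-oxy)phenyl]ethenyl}-4,4,5,5-tetramethyl-1,3,2-dioxaborolane | C=C(B1OC(C)(C)C(C)(C)O1)c1ccc(OCc2ccccc2)cc1OCOCC[Si](C)(C)C | intermediate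
11 | Mannich base: racemic 4-{3-[2-(4-benzyloxy-2-SEM-oxyphenyl)-1-(dibenzylamino)prop-2-en-1-yl]-2-hydroxy-6-(SEM-oxy)phenyl}-2-methylbutan-2-ol | C=C(c1ccc(OCc2ccccc2)cc1OCOCC[Si](C)(C)C)C(N(Cc1ccccc1)Cc1ccccc1)c1ccc(OCOCC[Si](C)(C)C)c(CCC(C)(C)O)c1O | intermediate
12 | ortho-quinone methide: 6-[2-(4-benzyloxy-2-SEM-oxyphenyl)prop-2-en-1-ylidene]-2-(3-hydroxy-3-methylbutyl)-3-(SEM-oxy)cyclohexa-2,4-dien-1-one (reactive Z isomer) | O=C1C(CCC(C)(C)O)=C(OCOCC[Si](C)(C)C)C=CC1=CC(=C)c1ccc(OCc2ccccc2)cc1OCOCC[Si](C)(C)C | intermediate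
13 | 4-{3-[4-(benzyloxy)-2-(SEM-oxy)phenyl]-7-(SEM-oxy)-2H-chromen-8-yl}-2-methylbutan-2-ol | CC(C)(O)CCc1c(OCOCC[Si](C)(C)C)ccc2C=C(c3ccc(OCc4ccccc4)cc3OCOCC[Si](C)(C)C)COc12 | intermediate
14 | 4-{(3R)-3-[4-(benzyloxy)-2-(SEM-oxy)phenyl]-7-(SEM-oxy)-3,4-dihydro-2H-chromen-8-yl}-2-methylbutan-2-ol | C[Si](C)(C)CCOCOc1cc(OCc2ccccc2)ccc1[C@@H]1COc2c(ccc(OCOCC[Si](C)(C)C)c2CCC(C)(C)O)C1 | intermediate
15 | 4-{(3R)-3-[4-hydroxy-2-(SEM-oxy)phenyl]-7-(SEM-oxy)-3,4-dihydro-2H-chromen-8-yl}-2-methylbutan-2-ol | C[Si](C)(C)CCOCOc1cc(O)ccc1[C@@H]1COc2c(ccc(OCOCC[Si](C)(C)C)c2CCC(C)(C)O)C1 | intermediate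
16 | 4-{(3R)-3-[4-(3-methylbut-2-enyloxy)-2-(SEM-oxy)phenyl]-7-(SEM-oxy)-3,4-dihydro-2H-chromen-8-yl}-2-methylbutan-2-ol | C[Si](C)(C)CCOCOc1cc(OCC=C(C)C)ccc1[C@@H]1COc2c(ccc(OCOCC[Si](C)(C)C)c2CCC(C)(C)O)C1 | intermediate
17 | ortho-dienone: 6-(2-methylbut-3-en-2-yl)-3-(SEM-oxy)-4-[(3R)-8-(3-hydroxy-3-methylbutyl)-7-(SEM-oxy)chroman-3-yl]cyclohexa-2,4-dien-1-one (mixture at the new sp3 ring carbon) | O=C1C=C(OCOCC[Si](C)(C)C)C([C@@H]2COc3c(ccc(OCOCC[Si](C)(C)C)c3CCC(C)(C)O)C2)=CC1C(C)(C)C=C | intermediate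
18 | 4-{(3R)-3-[4-hydroxy-5-(2-methylbut-3-en-2-yl)-2-(SEM-oxy)phenyl]-7-(SEM-oxy)-3,4-dihydro-2H-chromen-8-yl}-2-methylbutan-2-ol | C=CC(C)(C)c1cc([C@@H]2COc3c(ccc(OCOCC[Si](C)(C)C)c3CCC(C)(C)O)C2)c(OCOCC[Si](C)(C)C)cc1O | intermediate
19 | (3R)-3-[2,4-dihydroxy-5-(2-methylbut-3-en-2-yl)phenyl]-8-(3-hydroxy-3-methylbutyl)-3,4-dihydro-2H-chromen-7-ol (CNP0420388.1) | C=CC(C)(C)c1cc([C@@H]2COc3c(ccc(O)c3CCC(C)(C)O)C2)c(O)cc1O | target

Total step count: 12. Longest linear sequence: 9 steps (steps 1 to 3, then 7 to 12; the ring B branch, steps 4 to 6, then 7 to 12, is equally long).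

Steps most likely to fail

Step 7. Protodeboronation of the electron-rich 1-arylvinylboronate, or slow transfer of the hindered alkenyl group to the iminium ion, may outrun the cascade. The fallback avoids boron: it sets out from vinyl triflate 9 and aldehyde 6 and comes back at 13. A Nozaki–Hiyama–Kishi coupling (CrCl2 in excess, NiCl2 cat., DMF, rt) should give allylic alcohol F1. Mild acid-catalysed dehydration of F1 (PPTS cat., toluene, 80 °C) should give the same ortho-quinone methide 12, which closes O1–C2 by the same electrocyclisation to 13.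

Step 11. The allyl unit may migrate to the wrong ortho carbon (C3'), the prenyl group may be lost, or the product may rearrange or cyclise further at the high temperature. The fallback sets out from phenol 15, replaces steps 10 and 11, and comes back at 18. Ortho-iodination of the only free phenol at its less hindered ortho carbon (I2, morpholine, CH2Cl2, 0 °C) should give iodophenol F2. A γ-selective Suzuki–Miyaura coupling of F2 with prenyl pinacol boronate (Pd(OAc)2, bulky dialkylbiarylphosphine chosen for attack through the substituted allyl terminus, aq. K3PO4, THF, 40 °C) should then give 18.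

Step 8. Conversion or facial discrimination may be poor because the ortho-substituted 3-aryl group is twisted out of the alkene plane. The fallback sets out from 13, replaces steps 8 and 9, and comes back at 15. Hydrogenation over Pd/C (H2, EtOAc, rt) should reduce C3=C4 and remove the benzyl group in one operation to give racemic phenol F3. Resolution by preparative chromatography on a chiral stationary phase should then deliver the (3R) enantiomer 15.

Further compounds
F1 | step 7 | racemic 4-{3-[2-(4-benzyloxy-2-SEM-oxyphenyl)-1-hydroxyprop-2-en-1-yl]-2-hydroxy-6-(SEM-oxy)phenyl}-2-methylbutan-2-ol | C=C(c1ccc(OCc2ccccc2)cc1OCOCC[Si](C)(C)C)C(O)c1ccc(OCOCC[Si](C)(C)C)c(CCC(C)(C)O)c1O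
F2 | step 11 | 4-{(3R)-3-[4-hydroxy-5-iodo-2-(SEM-oxy)phenyl]-7-(SEM-oxy)-3,4-dihydro-2H-chromen-8-yl}-2-methylbutan-2-ol | C[Si](C)(C)CCOCOc1cc(O)c(I)cc1[C@@H]1COc2c(ccc(OCOCC[Si](C)(C)C)c2CCC(C)(C)O)C1
F3 | step 8 | racemic 4-{3-[4-hydroxy-2-(SEM-oxy)phenyl]-7-(SEM-oxy)-3,4-dihydro-2H-chromen-8-yl}-2-methylbutan-2-ol | C[Si](C)(C)CCOCOc1cc(O)ccc1C1COc2c(ccc(OCOCC[Si](C)(C)C)c2CCC(C)(C)O)C1
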